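**Retrosynthetic overview**
1. Feature: in the ten-membered ring C1–C10 the tertiary C8–OH sits next to the secondary C9–O, and C8 is also the β-carbon of the lactone carbonyl C19 (ring O–C7–C8–C17–C19). A C9 ketyl adding to C8 of a 4-alkoxy-3-methylbutenolide therefore forms C8–C9, closes the carbocycle and creates C8, C9 and C17 together.
2. Late disconnections: C6–Cl from the C6 alcohol with inversion (last step); acetates at C2, C9, C14; C11 spiro-epoxide from the ketone (sulfoxonium ylide); the ketone from a dioxolane.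
3. C8–C9 by SmI2 from a C9 aldehyde and a PMB tetronate. C9–C10 and C1–C2 by one copper-catalysed conjugate addition of a silylmethyl Grignard reagent (masked C9–OH) to 7-methyl-1,4-dioxaspiro[4.5]dec-6-en-8-one with aldol trapping by the C2 aldehyde; C14 by hydroxyl-directed reduction.
4. The aldehyde arm (C2–C8, C17–C19) comes from D-tartrate (C5–C8, both stereocentres C6 and C7), a 3-alkoxypropyl Grignard reagent (C2–C4) and ethyl propanoate (C17–C19).
5. Ring order: cyclohexane (bought), butenolide (lactonisation), ten-membered ring (key step), epoxide last.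

Key step: step 16

Assumption: atoms carry briarane numbers throughout (C15 = methyl on C1, C16 = methylene on C5, C18 = methyl on C17, C20 = epoxide CH2); the ligand antipode for the copper-catalysed addition is fixed by one trial run on the enone, because the sense of induction with a silylmethyl Grignard reagent cannot be predicted safely.

**Route**

Step 1
Reactants: 1 1,4-dioxaspiro[4.5]dec-6-en-8-one
Product: 2 7-iodo-1,4-dioxaspiro[4.5]dec-6-en-8-one
Conditions: I2, pyridine, CH2Cl2, 0 °C to rt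
Reagents that add atoms: iodine, [I][I]
Why: α-Iodination of a cyclic enone with iodine/pyridine (conjugate addition of pyridine, iodination of the enolate, elimination) marks the α-carbon that becomes C1 and leaves the ketal alone.

Step 2
Reactants: 2 7-iodo-1,4-dioxaspiro[4.5]dec-6-en-8-one
Product: 3 7-methyl-1,4-dioxaspiro[4.5]dec-6-en-8-one
Conditions: Me4Sn, Pd(PhCN)2Cl2 (5 mol %), AsPh3, CuI (10 mol %), NMP, 80 °C
Reagents that add atoms: tetramethylstannane, C[Sn](C)(C)C
Why: Stille coupling of an α-iodoenone places the C15 methyl on the enone α-carbon with unambiguous regiochemistry.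

Step 3
Reactants: 4 dimethyl (4S,5S)-2,2-dimethyl-1,3-dioxolane-4,5-dicarboxylate (acetonide of dimethyl D-tartrate)
Product: 5 (4S,5S)-N4,N5-dimethoxy-N4,N5,2,2-tetramethyl-1,3-dioxolane-4,5-dicarboxamide
Conditions: MeNH(OMe)·HCl, i-PrMgCl, THF, −20 to 0 °C
Reagents that add atoms: N,O-dimethylhydroxylamine hydrochloride, CNOC.Cl
Why: Aminolysis of both esters by the chloromagnesium amide gives the C2-symmetric bis-Weinreb amide, and the trans-dioxolane, being the stable arrangement, keeps C6 and C7 from epimerising.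

Step 4
Reactants: 5 (4S,5S)-bis-Weinreb amide; 6 1-[(3-bromopropoxy)methyl]-4-methoxybenzene
Product: 8 (4S,5S)-N-methoxy-5-[4-(4-methoxybenzyloxy)butanoyl]-N,2,2-trimethyl-1,3-dioxolane-4-carboxamide, via Grignard reagent 7 (not isolated)
Conditions: 6, Mg, THF, rt; then 5, THF, −20 to 0 °C; aq NH4Cl
Reagents that add atoms: none
Why: Grignard addition to a tartrate bis-Weinreb amide stops after one ketone is formed because the first magnesium chelate deactivates the second amide, and the two ends are equivalent, so the C4–C5 bond is made without a regiochemical question.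

Step 5
Reactants: 8 keto Weinreb amide
Product: 9 (4S,5R)-N-methoxy-5-[5-(4-methoxybenzyloxy)pent-1-en-2-yl]-N,2,2-trimethyl-1,3-dioxolane-4-carboxamide
Conditions: Ph3PCH3Br, KN(SiMe3)2, THF, 0 °C; then 8, −78 to 0 °C
Reagents that add atoms: methyltriphenylphosphonium bromide, C[P+](c1ccccc1)(c1ccccc1)c1ccccc1.[Br-]
Why: Wittig methylenation installs the C5=C16 methylene, the ketone reacting far faster than the Weinreb amide, and the trans-dioxolane is the stable configuration at the α-carbon C6 (its descriptor changes only through the priority rules).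

Step 6
Reactants: 9 methylene Weinreb amide; 10 ethyl propanoate
Product: 12 ethyl 3-[(4S,5R)-5-[5-(4-methoxybenzyloxy)pent-1-en-2-yl]-2,2-dimethyl-1,3-dioxolan-4-yl]-2-methyl-3-oxopropanoate (both C2 epimers), via lithium enolate 11 (not isolated)
Conditions: LiN(i-Pr)2, 10, THF, −78 °C; then 9, −78 to −40 °C; aq NH4Cl
Reagents that add atoms: none
Why: Claisen-type acylation of an ester enolate by a Weinreb amide gives the β-keto ester (C8, C17, C18, C19) without over-addition because the tetrahedral chelate lasts until work-up; the centre at C17 is lost again on enolisation.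

Step 7
Reactants: 12 β-keto ester
Product: 13 (5S)-4-hydroxy-5-[(1R)-1-hydroxy-5-(4-methoxybenzyloxy)-2-methylenepentyl]-3-methylfuran-2(5H)-one
Conditions: AcOH/H2O (4:1), 60 °C; then TsOH·H2O (cat.), toluene, 60 °C
Reagents that add atoms: none
Why: Acetal hydrolysis frees the C6/C7 diol and the γ-hydroxyl at C7 lactonises onto the ester (5-exo-trig, as in ascorbic-acid-type syntheses) to give the fully enolised, strongly acidic 3-methyltetronic acid in preference to the six-membered lactone through O6.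

Step 8
Reactants: 13 tetronic acid with free C6–OH
Product: 15 (5S)-5-[(1R)-1-(tert-butyldimethylsilyloxy)-5-(4-methoxybenzyloxy)-2-methylenepentyl]-4-hydroxy-3-methylfuran-2(5H)-one, via bis-silyl ether 14 (not isolated)
Conditions: TBSOTf, 2,6-lutidine, CH2Cl2, −78 to 0 °C; then aq citric acid, THF, rt
Reagents that add atoms: tert-butyldimethylsilyl trifluoromethanesulfonate, CC(C)(C)[Si](C)(C)OS(=O)(=O)C(F)(F)F
Why: The silyl triflate silylates the hindered allylic C6 hydroxyl and the enol, and the vinylogous silyl ester is hydrolysed on mild acidic work-up while the secondary silyl ether stays.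

Step 9
Reactants: 15 C6-silylated tetronic acid
Product: 16 (5S)-5-[(1R)-1-(tert-butyldimethylsilyloxy)-5-hydroxy-2-methylenepentyl]-4-hydroxy-3-methylfuran-2(5H)-one
Conditions: DDQ, CH2Cl2/H2O (10:1), 0 °C to rt
Reagents that add atoms: none
Why: DDQ cleaves the primary 4-methoxybenzyl ether oxidatively and frees the C2 hydroxyl before the second 4-methoxybenzyl group is introduced, so no selection between two such groups is ever needed.

Step 10
Reactants: 16 tetronic acid with free primary alcohol
Product: 17 (5S)-5-[(1R)-1-(tert-butyldimethylsilyloxy)-5-hydroxy-2-methylenepentyl]-4-(4-methoxybenzyloxy)-3-methylfuran-2(5H)-one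
Conditions: N,N′-diisopropyl-O-(4-methoxybenzyl)isourea, THF, 45 °C
Reagents that add atoms: N,N′-diisopropyl-O-(4-methoxybenzyl)isourea, COc1ccc(COC(=NC(C)C)NC(C)C)cc1
Why: O-Alkyl isoureas alkylate only acidic hydroxyls, so the tetronic acid is turned into its 4-O-(4-methoxybenzyl) tetronate and the primary alcohol is untouched.

Step 11
Reactants: 17 PMB tetronate alcohol
Product: 18 (5R)-5-(tert-butyldimethylsilyloxy)-5-[(2S)-3-(4-methoxybenzyloxy)-4-methyl-5-oxo-2,5-dihydrofuran-2-yl]-4-methylenepentanal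
Conditions: Dess–Martin periodinane, CH2Cl2, 0 °C to rt
Reagents that add atoms: none
Why: Dess–Martin oxidation gives the C2 aldehyde under near-neutral conditions that spare the base-sensitive C7–H of the tetronate.

Step 12
Reactants: 3 7-methyl-1,4-dioxaspiro[4.5]dec-6-en-8-one; 19 (chloromethyl)(isopropoxy)dimethylsilane; 18 tetronate aldehyde
Product: 22 β-hydroxy ketone (C1–C2 aldol adduct; C14 ketone; C10 CH2SiMe2(OiPr); 1S,2S,10R), via Grignard reagent 20 (not isolated), via magnesium enolate 21 (not isolated)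
Conditions: 19, Mg, THF, rt; then Cu(OTf)2 (4 mol %), 1-(1-hydroxy-4-methylpentan-2-yl)-3-mesityl-4,5-dihydroimidazolium hexafluorophosphate (one enantiomer, 5 mol %), 3, Et2O, −30 °C; then 18, −78 °C; aq NH4Cl
Reagents that add atoms: none
Why: Copper–NHC-catalysed enantioselective conjugate addition of a primary alkyl Grignard reagent to a 2-methylcycloalkenone with aldol trapping of the magnesium enolate (three-component coupling): the ligand sets C10, the aldehyde adds to the enolate face anti to the new C10 substituent (C2 arm trans to C9 at the quaternary C1), and the Zimmerman–Traxler chair of the ring-locked enolate (methyl cis to O–Mg, aldehyde chain equatorial) puts the C2 hydroxyl syn to the C1 methyl.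

Step 13
Reactants: 22 β-hydroxy ketone
Product: 24 triol (C2–OH; C14–OH; C9–OH; 1S,2S,10S,14S), via diol silane 23 (not isolated)
Conditions: Me4NBH(OAc)3, MeCN/AcOH (1:1), −25 °C; then KF, KHCO3, H2O2 (30 %), THF/MeOH, rt
Reagents that add atoms: hydrogen peroxide, OO
Why: Evans–Saksena reduction, in which the C2 hydroxyl binds boron and delivers hydride through a chair (C10 and C13 equatorial, C1 methyl axial), gives the 2,14-anti diol with the C14 hydroxyl cis to the C2 arm, and Tamao oxidation of the crude silane then converts C9–Si into C9–OH.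

Step 14
Reactants: 24 triol
Product: 25 tris(triethylsilyl) ether of 24
Conditions: TESOTf, 2,6-lutidine, CH2Cl2, −78 to 0 °C
Reagents that add atoms: triethylsilyl trifluoromethanesulfonate, CC[Si](CC)(CC)OS(=O)(=O)C(F)(F)F
Why: Exhaustive silylation with the triflate covers the two hindered secondary hydroxyls (C2, C14) and the primary C9 hydroxyl in one operation.

Step 15
Reactants: 25 tris(triethylsilyl) ether
Product: 26 C9 aldehyde (cyclisation precursor; C2 and C14 OTES; C6 OTBS; C11 dioxolane; PMB tetronate)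
Conditions: (COCl)2, DMSO, CH2Cl2, −78 to −35 °C; then Et3N, −78 to 0 °C
Reagents that add atoms: none
Why: Swern conditions cleave a primary triethylsilyl ether and oxidise it in the same flask while secondary silyl ethers stay, which gives the C9 aldehyde directly; C10 keeps its equatorial, thermodynamically preferred configuration.

Step 16
Reactants: 26 C9 aldehyde
Product: 27 tricyclic lactone (ten-membered ring closed; 9-OH; 8-O-PMB; saturated lactone; 1S,2S,6R,7S,8R,9S,10S,14S,17R)
Conditions: SmI2 (4 equiv, 0.1 M in THF), MeOH (4 equiv), THF (final 2 mM), 0 °C, 26 added by syringe pump over 8 h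
Reagents that add atoms: none
Why: Proposed new method: SmI2 transfers one electron to the C9 aldehyde, the ketyl radical adds to C8 (β-carbon of the vinylogous carbonate), a second electron turns the C17 radical into the samarium enolate and methanol protonates C17; the closest known reaction is the SmI2/MeOH ketyl cyclisation onto β-alkoxyacrylates, moved here to a cyclic tetronate acceptor and a carbocyclic medium ring. The ten-membered ring closes in the 10-exo-trig mode and the lactone ring stays intact. C8 is set because the ketyl attacks the tetronate face anti to the C6 substituent on C7, which gives the trans-fused lactone with the PMB-oxy group cis to C6. C9 is set because trivalent samarium bridges the ketyl oxygen and the C8 ether oxygen, so that O9 and O8 end up syn while C10 and C7 are anti. C17 is set by proton delivery from methanol held on the samarium of the C9 alkoxide, that is on the face of the new C8–C9 bond (not anti to it), which leaves the methyl cis to the C8 oxygen, the epimer that is also the more stable one on the lactone ring. The step needs ring closure to outrun pinacol dimerisation, simple reduction and loss of the C8 alkoxy group from the enolate, and high dilution with slow addition, the trans-diequatorial anchoring of both chain ends on the cyclohexane, the sp2 centres C5 and C8 and a proton source present from the start are expected to secure this.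

Step 17
Reactants: 27 tricyclic lactone
Product: 28 8,9-diol (C8–OH free; otherwise as 27)
Conditions: DDQ, CH2Cl2/H2O (10:1), 0 °C
Reagents that add atoms: none
Why: DDQ oxidises the tertiary 4-methoxybenzyl ether and water intercepts the oxocarbenium ion, which frees the C8 hydroxyl (an 8,9-anisylidene acetal, if formed with the neighbouring hydroxyl, would be hydrolysed in step 18).

Step 18
Reactants: 28 8,9-diol
Product: 29 tetraol ketone (2-, 8-, 9-, 14-OH; C11 ketone; C6 OTBS)
Conditions: AcOH/THF/H2O (3:1:1), 50 °C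
Reagents that add atoms: water, O
Why: Mild aqueous acid hydrolyses the dioxolane to the C11 ketone and removes both triethylsilyl ethers, while the more robust secondary tert-butyldimethylsilyl ether at C6 stays and keeps C6 apart from the hydroxyls that are to be acetylated.

Step 19
Reactants: 29 tetraol ketone
Product: 30 11,20-epoxide (11S; 2-, 8-, 9-, 14-OH; C6 OTBS)
Conditions: Me3S(O)I, NaH, DMSO/THF, rt to 40 °C
Reagents that add atoms: trimethylsulfoxonium iodide, C[S+](C)(C)=O.[I-]
Why: Corey–Chaykovsky epoxidation with dimethylsulfoxonium methylide forms the new C–C bond equatorially (the axial path is also blocked by the 1,3-diaxial C1 methyl), so the epoxide oxygen is axial and cis to C9 as required, and the ylide is too weak a base to deprotonate the alcohols or the lactone α-carbon.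

Step 20
Reactants: 30 epoxy tetraol
Product: 31 2,9,14-triacetate (C8–OH free; C6 OTBS)
Conditions: Ac2O, pyridine, 4-(dimethylamino)pyridine (cat.), CH2Cl2, rt
Reagents that add atoms: acetic anhydride, CC(=O)OC(C)=O
Why: Nucleophile-catalysed acylation esterifies the three secondary hydroxyls (C2, C9, C14) and leaves the tertiary C8 hydroxyl free, as in the target.

Step 21
Reactants: 31 triacetate silyl ether
Product: 32 C6 alcohol (6R; 2,9,14-triacetate; 8-OH; epoxide)
Conditions: Bu4NF, AcOH (1:1), THF, 0 °C to rt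
Reagents that add atoms: none
Why: Buffered fluoride removes the silyl ether at C6 without opening the epoxide or moving the acetates.

Step 22
Reactants: 32 C6 alcohol
Product: 33 CNP0104093.2 (target; 1S,2S,6S,7R,8R,9S,10S,11S,14S,17R)
Conditions: PPh3, Cl3CC(O)CCl3, CH2Cl2, −20 to 0 °C
Reagents that add atoms: hexachloroacetone, O=C(C(Cl)(Cl)Cl)C(Cl)(Cl)Cl
Why: Appel-type chlorination with triphenylphosphine/hexachloroacetone, the variant known to suppress allylic transposition, displaces the alkoxyphosphonium ion at C6 by SN2 with inversion (R alcohol to S chloride), and the tertiary C8 hydroxyl does not react.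

**Compound list**

1 | 1,4-dioxaspiro[4.5]dec-6-en-8-one | O=C1C=CC2(CC1)OCCO2 | starting material
2 | 7-iodo-1,4-dioxaspiro[4.5]dec-6-en-8-one | O=C1C(I)=CC2(CC1)OCCO2 | intermediate
3 | 7-methyl-1,4-dioxaspiro[4.5]dec-6-en-8-one | O=C1C(C)=CC2(CC1)OCCO2 | intermediate
4 | dimethyl (4S,5S)-2,2-dimethyl-1,3-dioxolane-4,5-dicarboxylate | COC(=O)[C@H]1OC(C)(C)O[C@@H]1C(=O)OC | starting material
5 | (4S,5S)-N4,N5-dimethoxy-N4,N5,2,2-tetramethyl-1,3-dioxolane-4,5-dicarboxamide | CON(C)C(=O)[C@H]1OC(C)(C)O[C@@H]1C(=O)N(C)OC | intermediate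
6 | 1-[(3-bromopropoxy)methyl]-4-methoxybenzene | COc1ccc(COCCCBr)cc1 | starting material
7 | [3-(4-methoxybenzyloxy)propyl]magnesium bromide | COc1ccc(COCCC[Mg]Br)cc1 | intermediate (not isolated)
8 | (4S,5S)-N-methoxy-5-[4-(4-methoxybenzyloxy)butanoyl]-N,2,2-trimethyl-1,3-dioxolane-4-carboxamide | COc1ccc(COCCCC(=O)[C@H]2OC(C)(C)O[C@@H]2C(=O)N(C)OC)cc1 | intermediate
9 | (4S,5R)-N-methoxy-5-[5-(4-methoxybenzyloxy)pent-1-en-2-yl]-N,2,2-trimethyl-1,3-dioxolane-4-carboxamide | COc1ccc(COCCCC(=C)[C@H]2OC(C)(C)O[C@@H]2C(=O)N(C)OC)cc1 | intermediate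
10 | ethyl propanoate | CCC(=O)OCC | starting material
11 | lithium enolate of ethyl propanoate | CC=C(OCC)O[Li] | intermediate (not isolated)
12 | ethyl 3-[(4S,5R)-5-[5-(4-methoxybenzyloxy)pent-1-en-2-yl]-2,2-dimethyl-1,3-dioxolan-4-yl]-2-methyl-3-oxopropanoate (both C2 epimers) | COc1ccc(COCCCC(=C)[C@H]2OC(C)(C)O[C@@H]2C(=O)C(C)C(=O)OCC)cc1 | intermediate
13 | (5S)-4-hydroxy-5-[(1R)-1-hydroxy-5-(4-methoxybenzyloxy)-2-methylenepentyl]-3-methylfuran-2(5H)-one | C=C(CCCOCc1ccc(OC)cc1)[C@@H](O)[C@@H]1OC(=O)C(C)=C1O | intermediate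
14 | (5S)-4-(tert-butyldimethylsilyloxy)-5-[(1R)-1-(tert-butyldimethylsilyloxy)-5-(4-methoxybenzyloxy)-2-methylenepentyl]-3-methylfuran-2(5H)-one | C=C(CCCOCc1ccc(OC)cc1)[C@@H](O[Si](C)(C)C(C)(C)C)[C@@H]1OC(=O)C(C)=C1O[Si](C)(C)C(C)(C)C | intermediate (not isolated)
15 | (5S)-5-[(1R)-1-(tert-butyldimethylsilyloxy)-5-(4-methoxybenzyloxy)-2-methylenepentyl]-4-hydroxy-3-methylfuran-2(5H)-one | C=C(CCCOCc1ccc(OC)cc1)[C@@H](O[Si](C)(C)C(C)(C)C)[C@@H]1OC(=O)C(C)=C1O | intermediate
16 | (5S)-5-[(1R)-1-(tert-butyldimethylsilyloxy)-5-hydroxy-2-methylenepentyl]-4-hydroxy-3-methylfuran-2(5H)-one | C=C(CCCO)[C@@H](O[Si](C)(C)C(C)(C)C)[C@@H]1OC(=O)C(C)=C1O | intermediate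
17 | (5S)-5-[(1R)-1-(tert-butyldimethylsilyloxy)-5-hydroxy-2-methylenepentyl]-4-(4-methoxybenzyloxy)-3-methylfuran-2(5H)-one | C=C(CCCO)[C@@H](O[Si](C)(C)C(C)(C)C)[C@@H]1OC(=O)C(C)=C1OCc1ccc(OC)cc1 | intermediate
18 | (5R)-5-(tert-butyldimethylsilyloxy)-5-[(2S)-3-(4-methoxybenzyloxy)-4-methyl-5-oxo-2,5-dihydrofuran-2-yl]-4-methylenepentanal | C=C(CCC=O)[C@@H](O[Si](C)(C)C(C)(C)C)[C@@H]1OC(=O)C(C)=C1OCc1ccc(OC)cc1 | intermediate
19 | (chloromethyl)(isopropoxy)dimethylsilane | CC(C)O[Si](C)(C)CCl | starting material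
20 | {[isopropoxy(dimethyl)silyl]methyl}magnesium chloride | CC(C)O[Si](C)(C)C[Mg]Cl | intermediate (not isolated)
21 | chloromagnesium enolate of (6R)-6-{[isopropoxy(dimethyl)silyl]methyl}-7-methyl-1,4-dioxaspiro[4.5]decan-8-one | CC1=C(O[Mg]Cl)CCC2(OCCO2)[C@@H]1C[Si](C)(C)OC(C)C | intermediate (not isolated)
22 | (6R,7S)-7-[(1S,5R)-5-(tert-butyldimethylsilyloxy)-1-hydroxy-5-[(2S)-3-(4-methoxybenzyloxy)-4-methyl-5-oxo-2,5-dihydrofuran-2-yl]-4-methylenepentyl]-6-{[isopropoxy(dimethyl)silyl]methyl}-7-methyl-1,4-dioxaspiro[4.5]decan-8-one | C=C(CC[C@H](O)[C@@]1(C)C(=O)CCC2(OCCO2)[C@@H]1C[Si](C)(C)OC(C)C)[C@@H](O[Si](C)(C)C(C)(C)C)[C@@H]1OC(=O)C(C)=C1OCc1ccc(OC)cc1 | intermediate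
23 | (6R,7S,8S)-7-[(1S,5R)-5-(tert-butyldimethylsilyloxy)-1-hydroxy-5-[(2S)-3-(4-methoxybenzyloxy)-4-methyl-5-oxo-2,5-dihydrofuran-2-yl]-4-methylenepentyl]-6-{[isopropoxy(dimethyl)silyl]methyl}-7-methyl-1,4-dioxaspiro[4.5]decan-8-ol | C=C(CC[C@H](O)[C@@]1(C)[C@@H](O)CCC2(OCCO2)[C@@H]1C[Si](C)(C)OC(C)C)[C@@H](O[Si](C)(C)C(C)(C)C)[C@@H]1OC(=O)C(C)=C1OCc1ccc(OC)cc1 | intermediate (not isolated)
24 | (6S,7S,8S)-7-[(1S,5R)-5-(tert-butyldimethylsilyloxy)-1-hydroxy-5-[(2S)-3-(4-methoxybenzyloxy)-4-methyl-5-oxo-2,5-dihydrofuran-2-yl]-4-methylenepentyl]-6-(hydroxymethyl)-7-methyl-1,4-dioxaspiro[4.5]decan-8-ol | C=C(CC[C@H](O)[C@@]1(C)[C@@H](O)CCC2(OCCO2)[C@@H]1CO)[C@@H](O[Si](C)(C)C(C)(C)C)[C@@H]1OC(=O)C(C)=C1OCc1ccc(OC)cc1 | intermediate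
25 | (6S,7S,8S)-7-[(1S,5R)-5-(tert-butyldimethylsilyloxy)-5-[(2S)-3-(4-methoxybenzyloxy)-4-methyl-5-oxo-2,5-dihydrofuran-2-yl]-4-methylene-1-(triethylsilyloxy)pentyl]-7-methyl-8-(triethylsilyloxy)-6-[(triethylsilyloxy)methyl]-1,4-dioxaspiro[4.5]decane | C=C(CC[C@H](O[Si](CC)(CC)CC)[C@@]1(C)[C@@H](O[Si](CC)(CC)CC)CCC2(OCCO2)[C@@H]1CO[Si](CC)(CC)CC)[C@@H](O[Si](C)(C)C(C)(C)C)[C@@H]1OC(=O)C(C)=C1OCc1ccc(OC)cc1 | intermediate
26 | (6S,7S,8S)-7-[(1S,5R)-5-(tert-butyldimethylsilyloxy)-5-[(2S)-3-(4-methoxybenzyloxy)-4-methyl-5-oxo-2,5-dihydrofuran-2-yl]-4-methylene-1-(triethylsilyloxy)pentyl]-7-methyl-8-(triethylsilyloxy)-1,4-dioxaspiro[4.5]decane-6-carbaldehyde | C=C(CC[C@H](O[Si](CC)(CC)CC)[C@@]1(C)[C@@H](O[Si](CC)(CC)CC)CCC2(OCCO2)[C@@H]1C=O)[C@@H](O[Si](C)(C)C(C)(C)C)[C@@H]1OC(=O)C(C)=C1OCc1ccc(OC)cc1 | intermediate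
27 | tricyclic lactone (briarane numbering): ten-membered ring C1–C10 with 5(16)-methylene, trans-fused to the cyclohexane and to the γ-lactone O–C7–C8–C17(CH3)–C19(=O); 9-OH; 8-O-(4-methoxybenzyl); 2- and 14-O-triethylsilyl; 6-O-tert-butyldimethylsilyl; 11-ethylene ketal; (1S,2S,6R,7S,8R,9S,10S,14S,17R) | C=C1CC[C@H](O[Si](CC)(CC)CC)[C@@]2(C)[C@@H](O[Si](CC)(CC)CC)CCC3(OCCO3)[C@@H]2[C@H](O)[C@]2(OCc4ccc(OC)cc4)[C@@H](C)C(=O)O[C@H]2[C@@H]1O[Si](C)(C)C(C)(C)C | intermediate
28 | as 27 with free 8-OH (8,9-syn diol); (1S,2S,6R,7S,8R,9S,10S,14S,17R) | C=C1CC[C@H](O[Si](CC)(CC)CC)[C@@]2(C)[C@@H](O[Si](CC)(CC)CC)CCC3(OCCO3)[C@@H]2[C@H](O)[C@]2(O)[C@@H](C)C(=O)O[C@H]2[C@@H]1O[Si](C)(C)C(C)(C)C | intermediate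
29 | tetraol ketone: 2-, 8-, 9-, 14-OH; 11-oxo; 6-O-tert-butyldimethylsilyl; 5(16)-ene; 19,7-lactone; (1S,2S,6R,7S,8R,9S,10S,14S,17R) | C=C1CC[C@H](O)[C@@]2(C)[C@@H](O)CCC(=O)[C@@H]2[C@H](O)[C@]2(O)[C@@H](C)C(=O)O[C@H]2[C@@H]1O[Si](C)(C)C(C)(C)C | intermediate
30 | 11,20-epoxide of 29 (spiro-epoxide at C11, oxygen cis to C9; 11S) with 2-, 8-, 9-, 14-OH and 6-O-tert-butyldimethylsilyl | C=C1CC[C@H](O)[C@@]2(C)[C@@H](O)CC[C@@]3(CO3)[C@@H]2[C@H](O)[C@]2(O)[C@@H](C)C(=O)O[C@H]2[C@@H]1O[Si](C)(C)C(C)(C)C | intermediate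
31 | 2,9,14-triacetate of 30 (8-OH free; 6-O-tert-butyldimethylsilyl) | C=C1CC[C@H](OC(C)=O)[C@@]2(C)[C@@H](OC(C)=O)CC[C@@]3(CO3)[C@@H]2[C@H](OC(C)=O)[C@]2(O)[C@@H](C)C(=O)O[C@H]2[C@@H]1O[Si](C)(C)C(C)(C)C | intermediate
32 | (6R)-alcohol: 2,9,14-triacetoxy-6,8-dihydroxy-11,20-epoxy-5(16)-ene 19,7-lactone | C=C1CC[C@H](OC(C)=O)[C@@]2(C)[C@@H](OC(C)=O)CC[C@@]3(CO3)[C@@H]2[C@H](OC(C)=O)[C@]2(O)[C@@H](C)C(=O)O[C@H]2[C@@H]1O | intermediate
33 | CNP0104093.2: (1S,2S,6S,7R,8R,9S,10S,11S,14S,17R)-2,9,14-triacetoxy-6-chloro-8-hydroxy-11,20-epoxy-5(16)-ene 19,7-lactone (briarane numbering) | C=C1CC[C@H](OC(C)=O)[C@@]2(C)[C@@H](OC(C)=O)CC[C@@]3(CO3)[C@@H]2[C@H](OC(C)=O)[C@]2(O)[C@@H](C)C(=O)O[C@H]2[C@H]1Cl | target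

**Step count and risks**

Total step count: 22. Longest linear sequence: 20 steps (steps 3–22, from 4).

Most likely to fail, in this order:

Step 16 (carries the new-method label). The 10-exo closure may be slower than bimolecular pinacol coupling or than further reduction of the ketyl to the primary alcohol; the samarium enolate may expel the C8 alkoxy group; and the C9 and C17 faces may not be well differentiated.

Step 12. The α-silylalkyl group may transfer slowly, so that 1,2-addition competes; the copper catalyst may give low enantiofacial selectivity with this Grignard reagent; and the enolate may take the C7 proton of the tetronate instead of adding to the aldehyde. The fallback replaces asymmetric catalysis by resolution through the enantiopure aldehyde. It sets out from 3, 19 and 18. Grignard reagent 20 is added to 3 with CuBr·SMe2 (5 mol %) and no chiral ligand, and the racemic magnesium enolate is treated with 18 at −78 °C. The side-chain stereocentres are remote, so both enolate antipodes should add alike and give 22 together with its diastereomer of opposite configuration at C1, C2 and C10, F1. The two are separated by chromatography and the route is rejoined at 22.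

Step 22. Chloride may attack the methylene terminus C16 (allylic transposition), or the alkoxyphosphonium ion may eliminate, instead of direct displacement at the hindered C6.

**Further compounds**

F1 | step 12 | (6S,7R)-7-[(1R,5R)-5-(tert-butyldimethylsilyloxy)-1-hydroxy-5-[(2S)-3-(4-methoxybenzyloxy)-4-methyl-5-oxo-2,5-dihydrofuran-2-yl]-4-methylenepentyl]-6-{[isopropoxy(dimethyl)silyl]methyl}-7-methyl-1,4-dioxaspiro[4.5]decan-8-one (diastereomer of 22) | C=C(CC[C@@H](O)[C@]1(C)C(=O)CCC2(OCCO2)[C@H]1C[Si](C)(C)OC(C)C)[C@@H](O[Si](C)(C)C(C)(C)C)[C@@H]1OC(=O)C(C)=C1OCc1ccc(OC)cc1
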